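**Retrosynthetic overview**

1. The target comes from the N-tosyl tetrahydroisoquinoline 29 by O-desilylation, loss of sulfinate, dehydrogenation of the nitrogen ring and O-debenzylation.
2. Structural feature: in isoquinoline numbering, C7 (naphthyl) and C8 (oxygen) are adjacent and correspond to the two carbons of an aryl ynol ether, while C8a–C4a–C5–C6 correspond to C3–C4–C5–C6 of a 2-pyrone fused to the saturated nitrogen ring. Cutting C6–C7 and C8–C8a gives pyrone 10 and naphthyl siloxyalkyne 27.
3. Pyrone 10: the nitrogen ring is made first (reductive amination, N-tosylation, Dieckmann), then the pyrone ring (enol triflate, ethoxyvinyl Suzuki coupling, acid lactonisation).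
4. Siloxyalkyne 27: the second naphthalene ring is closed by aryne acyl-alkylation of 3-benzyloxybenzyne with acetylacetone and aldol condensation, followed by O-methylation, C4 iodination, Sonogashira coupling, acetylide oxidation and O-silylation.
5. Ring order: piperidine, then pyrone; naphthalene separately; the benzene ring of the isoquinoline by (4+2) addition with loss of CO2; the pyridine ring is aromatised last.

Key step: step 15

Remark: the target SMILES defines no configuration at the C7–C1' biaryl axis, so the axis is formed without control and the atropisomers of 33 would be separated on a chiral stationary phase if one enantiomer is required; the sp3 centres at C1 and C3 carried through 4–31 are stereoisomer mixtures that are erased on aromatisation.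

**Route**

Step 1
Reactants: 1 ethyl 3-aminobutanoate (racemic); 2 ethyl acetoacetate
Product: 4 diethyl 3,3'-azanediyldibutanoate (meso/racemic mixture), via enamino ester 3 (not isolated)
Conditions: MgSO4, CH2Cl2, rt; then NaBH(OAc)3, AcOH, 0 °C to rt
Reagents that add atoms: none
Why: Reductive amination of a β-keto ester: the amine condenses to the hydrogen-bonded Z-enamino ester, which the acyloxyborohydride reduces through its iminium tautomer in acetic acid; the new centre is not controlled and is erased later.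

Step 2
Reactants: 4 diethyl 3,3'-azanediyldibutanoate
Product: 5 diethyl 3,3'-[(4-methylbenzenesulfonyl)azanediyl]dibutanoate
Conditions: TsCl, pyridine, DMAP (cat.), 50 °C
Reagents that add atoms: 4-methylbenzenesulfonyl chloride, Cc1ccc(cc1)S(Cl)(=O)=O
Why: N-Sulfonylation of a secondary amine; the di-sec-alkyl amine is hindered, so a nucleophilic catalyst and gentle warming are used.

Step 3
Reactants: 5 diethyl 3,3'-[(4-methylbenzenesulfonyl)azanediyl]dibutanoate
Product: 6 ethyl 2,6-dimethyl-1-(4-methylbenzenesulfonyl)-4-oxopiperidine-3-carboxylate (stereoisomer and keto/enol mixture)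
Conditions: KOtBu, THF, 0 °C to rt; 1 M HCl
Reagents that add atoms: none
Why: Dieckmann condensation of a symmetrical diester can give only one constitution and is driven by deprotonation of the β-keto ester, so any reversible retro-aza-Michael opening should be funnelled back into the ring.

Step 4
Reactants: 6 ethyl 2,6-dimethyl-1-(4-methylbenzenesulfonyl)-4-oxopiperidine-3-carboxylate
Product: 7 ethyl 2,6-dimethyl-1-(4-methylbenzenesulfonyl)-4-[(trifluoromethanesulfonyl)oxy]-1,2,5,6-tetrahydropyridine-3-carboxylate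
Conditions: NaH, THF, 0 °C; PhNTf2, 0 °C to rt
Reagents that add atoms: N-phenylbis(trifluoromethanesulfonimide), O=S(=O)(N(c1ccccc1)S(=O)(=O)C(F)(F)F)C(F)(F)F
Why: O-Triflation of the stabilised β-keto ester enolate gives the vinyl triflate (enol triflate formation).

Step 5
Reactants: 7 the vinyl triflate; 8 2-[(E)-2-ethoxyethenyl]-4,4,5,5-tetramethyl-1,3,2-dioxaborolane
Product: 9 ethyl 4-[(E)-2-ethoxyethenyl]-2,6-dimethyl-1-(4-methylbenzenesulfonyl)-1,2,5,6-tetrahydropyridine-3-carboxylate
Conditions: Pd(dppf)Cl2 (5 mol %), K3PO4, 1,4-dioxane/H2O, 80 °C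
Reagents that add atoms: none
Why: Suzuki–Miyaura coupling of an electron-poor vinyl triflate with an alkenyl boronate places the masked acetaldehyde unit cis to the ester across the ring double bond.

Step 6
Reactants: 9 the ethoxyvinyl ester
Product: 10 6,8-dimethyl-7-(4-methylbenzenesulfonyl)-5,6,7,8-tetrahydro-1H-pyrano[3,4-c]pyridin-1-one (cis/trans mixture)
Conditions: TsOH·H2O, PhMe, 80 °C
Reagents that add atoms: water, O
Why: Acid hydrolysis of the enol ether to the aldehyde (or its oxocarbenium ion) followed by enol lactonisation onto the cis ester closes the 2-pyrone, the same lactonisation that converts 2-(2-ethoxyvinyl) benzoates into isocoumarins.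

Step 7
Reactants: 11 3-(benzyloxy)phenol
Product: 12 3-(benzyloxy)phenyl N-(propan-2-yl)carbamate
Conditions: iPrNCO, Et3N (cat.), CH2Cl2, rt
Reagents that add atoms: isopropyl isocyanate, CC(C)N=C=O
Why: Base-catalysed addition of the phenol to the isocyanate installs a carbamate that directs metalation and can later be removed under mild base.

Step 8
Reactants: 12 3-(benzyloxy)phenyl N-(propan-2-yl)carbamate
Product: 15 3-(benzyloxy)-2-(trimethylsilyl)phenyl N-(propan-2-yl)carbamate, via N-TBS carbamate 13 (not isolated), via N-TBS C-TMS carbamate 14 (not isolated)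
Conditions: TBSOTf, TMEDA, Et2O, 0 °C to rt; n-BuLi, TMEDA, −78 °C; TMSCl, −78 °C to rt; aq NaHSO4
Reagents that add atoms: chlorotrimethylsilane, C[Si](C)(C)Cl; tert-butyldimethylsilyl triflate, CC(C)(C)[Si](C)(C)OS(=O)(=O)C(F)(F)F (silyl group carried only in 13 and 14)
Why: Directed ortho-metalation: temporary N-silylation masks the N–H, lithiation occurs at C2 between the two oxygen groups and is quenched by TMSCl, and the N-silyl group is lost on acidic work-up; the low temperature should spare the benzylic C–H of the ether.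

Step 9
Reactants: 15 3-(benzyloxy)-2-(trimethylsilyl)phenyl N-(propan-2-yl)carbamate
Product: 17 3-(benzyloxy)-2-(trimethylsilyl)phenyl trifluoromethanesulfonate, via silylphenol 16 (not isolated)
Conditions: DBU, Et2NH, MeCN, 40 °C; then PhNTf2, rt
Reagents that add atoms: N-phenylbis(trifluoromethanesulfonimide), O=S(=O)(N(c1ccccc1)S(=O)(=O)C(F)(F)F)C(F)(F)F
Why: E1cB cleavage of the N-monoalkyl carbamate (the isocyanate is trapped by diethylamine) frees the phenoxide without acid, so the aryl–silicon bond survives, and triflation in the same flask gives the fluoride-triggered aryne precursor.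

Step 10
Reactants: 17 3-(benzyloxy)-2-(trimethylsilyl)phenyl trifluoromethanesulfonate; 18 pentane-2,4-dione
Product: 20 8-(benzyloxy)-3-methylnaphthalen-1-ol, via diketone 19 (not isolated)
Conditions: CsF, MeCN, 80 °C; then NaOMe, MeOH, 50 °C; aq HCl
Reagents that add atoms: none
Why: Aryne acyl-alkylation: the diketone enolate attacks 3-benzyloxybenzyne at the carbon meta to oxygen, the aryl anion adds to an acetyl group and the four-membered alkoxide fragments, placing the acetyl next to OBn; methoxide then effects the intramolecular aldol condensation of the aryl methyl ketone enolate onto the unhindered aliphatic ketone to give the 1-naphthol.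

Step 11
Reactants: 20 8-(benzyloxy)-3-methylnaphthalen-1-ol
Product: 21 8-(benzyloxy)-1-methoxy-3-methylnaphthalene
Conditions: MeI, K2CO3, DMF, 40 °C
Reagents that add atoms: iodomethane, CI
Why: Williamson O-methylation of the naphthol.

Step 12
Reactants: 21 8-(benzyloxy)-1-methoxy-3-methylnaphthalene
Product: 22 5-(benzyloxy)-1-iodo-4-methoxy-2-methylnaphthalene
Conditions: NIS, TFA (cat.), MeCN, 0 °C to rt
Reagents that add atoms: N-iodosuccinimide, O=C1CCC(=O)N1I
Why: Electrophilic aromatic iodination should go to the α-position para to methoxy and ortho to methyl, which is activated by two donors, whereas C5 has only the para benzyloxy group.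

Step 13
Reactants: 22 5-(benzyloxy)-1-iodo-4-methoxy-2-methylnaphthalene; 23 ethynyl(trimethyl)silane
Product: 25 5-(benzyloxy)-1-ethynyl-4-methoxy-2-methylnaphthalene, via TMS-alkyne 24 (not isolated)
Conditions: Pd(PPh3)2Cl2, CuI, Et3N, THF, 60 °C; then K2CO3, MeOH, rt
Reagents that add atoms: none
Why: Sonogashira coupling of the aryl iodide followed by methanolysis of the alkynyl–silicon bond gives the terminal arylalkyne.

Step 14
Reactants: 25 5-(benzyloxy)-1-ethynyl-4-methoxy-2-methylnaphthalene
Product: 27 ({[5-(benzyloxy)-4-methoxy-2-methylnaphthalen-1-yl]ethynyl}oxy)tri(propan-2-yl)silane, via lithium ynolate 26 (not isolated)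
Conditions: LiHMDS, t-BuOOH, THF, −78 to 0 °C; then TIPSOTf, −78 °C
Reagents that add atoms: tert-butyl hydroperoxide, CC(C)(C)OO; triisopropylsilyl triflate, CC(C)[Si](C(C)C)(C(C)C)OS(=O)(=O)C(F)(F)F
Why: Acetylide oxidation: the lithium acetylide takes an oxygen atom from lithium tert-butyl peroxide to give the lithium ynolate, which the bulky silyl triflate traps on oxygen as the siloxyalkyne.

Step 15
Reactants: 10 the bicyclic 2-pyrone; 27 the naphthyl siloxyalkyne
Product: 29 7-[5-(benzyloxy)-4-methoxy-2-methylnaphthalen-1-yl]-1,3-dimethyl-2-(4-methylbenzenesulfonyl)-8-[(triisopropylsilyl)oxy]-1,2,3,4-tetrahydroisoquinoline (stereoisomer mixture), via bridged lactone 28 (not isolated)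
Conditions: PhMe, 120 °C, sealed tube, Ar (27 in excess)
Reagents that add atoms: none
Why: Proposed new method: the electron-rich siloxyalkyne should add as the 2π partner across C6 and C3 of the 2-pyrone in an asynchronous inverse-demand (4+2) cycloaddition, its nucleophilic naphthyl-bearing carbon bonding first to the unsubstituted electrophilic pyrone C6 and its oxygen-bearing carbon closing onto C3, to give bridged lactone 28, which expels CO2 by retro-(4+2) to the arene. The closest known reaction types are the thermal Diels–Alder/CO2-loss sequences of 2-pyrones with ynamines and with alkynylboronates and the silver-catalysed formal inverse-demand cycloaddition of 1,2-diazines with siloxyalkynes; a siloxyalkyne has not been shown with a 2-pyrone. The benzene ring of the tetrahydroisoquinoline is closed by intermolecular cycloaddition followed by cycloreversion, forming C6–C7 and C8–C8a. No stereocentre is created: C1 and C3 are carried as mixtures and the new biaryl axis forms without control. The step needs regioselectivity, which polarity (the ynol ether β-carbon to pyrone C6, the site where nucleophiles attack pyrones) and sterics (the naphthyl carbon at the unsubstituted diene terminus) should both secure. The triisopropylsilyl group and the moderate temperature are chosen so that cycloaddition can outrun the 1,3-silyl shift of 27 to a silylketene.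

Step 16
Reactants: 29 the silyl ether
Product: 30 7-[5-(benzyloxy)-4-methoxy-2-methylnaphthalen-1-yl]-1,3-dimethyl-2-(4-methylbenzenesulfonyl)-1,2,3,4-tetrahydroisoquinolin-8-ol
Conditions: TBAF, THF, 0 °C to rt
Reagents that add atoms: none
Why: Fluoride cleavage of the aryl silyl ether frees the C8 phenol.

Step 17
Reactants: 30 the N-tosyl phenol
Product: 31 7-[5-(benzyloxy)-4-methoxy-2-methylnaphthalen-1-yl]-1,3-dimethyl-3,4-dihydroisoquinolin-8-ol
Conditions: KOtBu, DMSO, 70 °C, Ar
Reagents that add atoms: none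
Why: Base-induced 1,2-elimination of p-toluenesulfinate across the benzylic C1–N bond of the sulfonamide gives the conjugated C1=N imine and erases the C1 centre.

Step 18
Reactants: 31 the dihydroisoquinoline
Product: 33 7-(5-hydroxy-4-methoxy-2-methylnaphthalen-1-yl)-1,3-dimethylisoquinolin-8-ol (ent-dioncophylleine A after separation of the atropisomers), via O-benzyl isoquinoline 32 (not isolated)
Conditions: Pd/C, mesitylene, 165 °C, Ar; then EtOH, H2 (1 atm), rt
Reagents that add atoms: none
Why: Catalytic dehydrogenation of the 3,4-dihydroisoquinoline over Pd/C is driven by aromatisation and erases C3, and hydrogenolysis of the aryl benzyl ether on the same catalyst then frees the naphthol.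

**Compound list**

1 | ethyl 3-aminobutanoate (racemic) | CCOC(=O)CC(C)N | starting material
2 | ethyl acetoacetate | CCOC(=O)CC(C)=O | starting material
3 | ethyl (Z)-3-[(4-ethoxy-4-oxobutan-2-yl)amino]but-2-enoate | CCOC(=O)/C=C(/C)NC(C)CC(=O)OCC | intermediate
4 | diethyl 3,3'-azanediyldibutanoate (meso/racemic mixture) | CCOC(=O)CC(C)NC(C)CC(=O)OCC | intermediate
5 | diethyl 3,3'-[(4-methylbenzenesulfonyl)azanediyl]dibutanoate | CCOC(=O)CC(C)N(C(C)CC(=O)OCC)S(=O)(=O)c1ccc(C)cc1 | intermediate
6 | ethyl 2,6-dimethyl-1-(4-methylbenzenesulfonyl)-4-oxopiperidine-3-carboxylate (stereoisomer mixture) | CCOC(=O)C1C(C)N(S(=O)(=O)c2ccc(C)cc2)C(C)CC1=O | intermediate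
7 | ethyl 2,6-dimethyl-1-(4-methylbenzenesulfonyl)-4-[(trifluoromethanesulfonyl)oxy]-1,2,5,6-tetrahydropyridine-3-carboxylate (cis/trans mixture) | CCOC(=O)C1=C(OS(=O)(=O)C(F)(F)F)CC(C)N(S(=O)(=O)c2ccc(C)cc2)C1C | intermediate
8 | 2-[(E)-2-ethoxyethenyl]-4,4,5,5-tetramethyl-1,3,2-dioxaborolane | CCO/C=C/B1OC(C)(C)C(C)(C)O1 | starting material
9 | ethyl 4-[(E)-2-ethoxyethenyl]-2,6-dimethyl-1-(4-methylbenzenesulfonyl)-1,2,5,6-tetrahydropyridine-3-carboxylate (cis/trans mixture) | CCO/C=C/C1=C(C(=O)OCC)C(C)N(S(=O)(=O)c2ccc(C)cc2)C(C)C1 | intermediate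
10 | 6,8-dimethyl-7-(4-methylbenzenesulfonyl)-5,6,7,8-tetrahydro-1H-pyrano[3,4-c]pyridin-1-one (cis/trans mixture) | O=C1OC=CC2=C1C(C)N(S(=O)(=O)c1ccc(C)cc1)C(C)C2 | intermediate
11 | 3-(benzyloxy)phenol | Oc1cccc(OCc2ccccc2)c1 | starting material
12 | 3-(benzyloxy)phenyl N-(propan-2-yl)carbamate | CC(C)NC(=O)Oc1cccc(OCc2ccccc2)c1 | intermediate
13 | 3-(benzyloxy)phenyl N-[tert-butyl(dimethyl)silyl]-N-(propan-2-yl)carbamate | CC(C)N(C(=O)Oc1cccc(OCc2ccccc2)c1)[Si](C)(C)C(C)(C)C | intermediate
14 | 3-(benzyloxy)-2-(trimethylsilyl)phenyl N-[tert-butyl(dimethyl)silyl]-N-(propan-2-yl)carbamate | CC(C)N(C(=O)Oc1cccc(OCc2ccccc2)c1[Si](C)(C)C)[Si](C)(C)C(C)(C)C | intermediate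
15 | 3-(benzyloxy)-2-(trimethylsilyl)phenyl N-(propan-2-yl)carbamate | CC(C)NC(=O)Oc1cccc(OCc2ccccc2)c1[Si](C)(C)C | intermediate
16 | 3-(benzyloxy)-2-(trimethylsilyl)phenol | Oc1cccc(OCc2ccccc2)c1[Si](C)(C)C | intermediate
17 | 3-(benzyloxy)-2-(trimethylsilyl)phenyl trifluoromethanesulfonate | C[Si](C)(C)c1c(OCc2ccccc2)cccc1OS(=O)(=O)C(F)(F)F | intermediate
18 | pentane-2,4-dione (acetylacetone) | CC(=O)CC(C)=O | starting material
19 | 1-[2-acetyl-3-(benzyloxy)phenyl]propan-2-one | CC(=O)Cc1cccc(OCc2ccccc2)c1C(C)=O | intermediate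
20 | 8-(benzyloxy)-3-methylnaphthalen-1-ol | Cc1cc(O)c2c(OCc3ccccc3)cccc2c1 | intermediate
21 | 8-(benzyloxy)-1-methoxy-3-methylnaphthalene | COc1cc(C)cc2cccc(OCc3ccccc3)c12 | intermediate
22 | 5-(benzyloxy)-1-iodo-4-methoxy-2-methylnaphthalene | COc1cc(C)c(I)c2cccc(OCc3ccccc3)c12 | intermediate
23 | ethynyl(trimethyl)silane | C#C[Si](C)(C)C | starting material
24 | {[5-(benzyloxy)-4-methoxy-2-methylnaphthalen-1-yl]ethynyl}(trimethyl)silane | COc1cc(C)c(C#C[Si](C)(C)C)c2cccc(OCc3ccccc3)c12 | intermediate
25 | 5-(benzyloxy)-1-ethynyl-4-methoxy-2-methylnaphthalene | COc1cc(C)c(C#C)c2cccc(OCc3ccccc3)c12 | intermediate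
26 | lithium 2-[5-(benzyloxy)-4-methoxy-2-methylnaphthalen-1-yl]ethyn-1-olate | [Li+].[O-]C#Cc1c(C)cc(OC)c2c(OCc3ccccc3)cccc12 | intermediate
27 | ({[5-(benzyloxy)-4-methoxy-2-methylnaphthalen-1-yl]ethynyl}oxy)tri(propan-2-yl)silane | CC(C)[Si](C(C)C)(C(C)C)OC#Cc1c(C)cc(OC)c2c(OCc3ccccc3)cccc12 | intermediate
28 | (4+2) adduct with a 2-oxabicyclo[2.2.2]octa-5,7-dien-3-one core fused to the N-tosyl piperidine: lactone oxygen on the former pyrone C6, lactone carbonyl on the former pyrone C3, naphthyl and triisopropylsiloxy groups on the new double bond (stereoisomer mixture) | O=C1OC2C=C3CC(C)N(S(=O)(=O)c4ccc(C)cc4)C(C)C31C(O[Si](C(C)C)(C(C)C)C(C)C)=C2c1c(C)cc(OC)c2c(OCc3ccccc3)cccc12 | intermediate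
29 | 7-[5-(benzyloxy)-4-methoxy-2-methylnaphthalen-1-yl]-1,3-dimethyl-2-(4-methylbenzenesulfonyl)-8-[(triisopropylsilyl)oxy]-1,2,3,4-tetrahydroisoquinoline (stereoisomer mixture) | CC1Cc2ccc(-c3c(C)cc(OC)c4c(OCc5ccccc5)cccc34)c(O[Si](C(C)C)(C(C)C)C(C)C)c2C(C)N1S(=O)(=O)c1ccc(C)cc1 | intermediate
30 | 7-[5-(benzyloxy)-4-methoxy-2-methylnaphthalen-1-yl]-1,3-dimethyl-2-(4-methylbenzenesulfonyl)-1,2,3,4-tetrahydroisoquinolin-8-ol (stereoisomer mixture) | CC1Cc2ccc(-c3c(C)cc(OC)c4c(OCc5ccccc5)cccc34)c(O)c2C(C)N1S(=O)(=O)c1ccc(C)cc1 | intermediate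
31 | 7-[5-(benzyloxy)-4-methoxy-2-methylnaphthalen-1-yl]-1,3-dimethyl-3,4-dihydroisoquinolin-8-ol (stereoisomer mixture) | CC1Cc2ccc(-c3c(C)cc(OC)c4c(OCc5ccccc5)cccc34)c(O)c2C(C)=N1 | intermediate
32 | 7-[5-(benzyloxy)-4-methoxy-2-methylnaphthalen-1-yl]-1,3-dimethylisoquinolin-8-ol | COc1cc(C)c(-c2ccc3cc(C)nc(C)c3c2O)c2cccc(OCc3ccccc3)c12 | intermediate
33 | 7-(5-hydroxy-4-methoxy-2-methylnaphthalen-1-yl)-1,3-dimethylisoquinolin-8-ol (ent-dioncophylleine A) | COc1cc(C)c(-c2ccc3cc(C)nc(C)c3c2O)c2cccc(O)c12 | target

**Step count**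

Total: 18 steps. Longest linear sequence: 12 steps (steps 7–18, from 3-(benzyloxy)phenol); the pyrone arm (steps 1–6) joins at step 15.

**Steps most likely to fail**

Step 15 (the proposed new method). The cycloaddition may be slower than the thermal shift of silicon from oxygen to carbon in 27, because the 3,4-dialkyl pyrone is a weak acceptor and the C8–C8a bond must form at a fully substituted diene terminus next to a bulky siloxy group; adventitious acid would also protonate and consume the ynol ether. The fallback uses known chemistry and replaces the cycloaddition by ring formation with ammonia and a biaryl cross-coupling. It sets out from diketone 19 (isolated after the fluoride stage of step 10) and from iodide 22, and comes back to the route at 32. Condensation of 19 with ammonia (NH4OAc, AcOH, 80 °C) should close the pyridine ring to 8-(benzyloxy)-1,3-dimethylisoquinoline F1. Hydrogenolysis (H2, Pd/C, EtOH) would give 1,3-dimethylisoquinolin-8-ol F2, and amine-mediated ortho-bromination of the phenol (NBS, iPr2NH cat., CH2Cl2) would give 7-bromo-1,3-dimethylisoquinolin-8-ol F3. Miyaura borylation of 22 (B2pin2, Pd(dppf)Cl2, KOAc, dioxane, 90 °C) would give 2-[5-(benzyloxy)-4-methoxy-2-methylnaphthalen-1-yl]-4,4,5,5-tetramethyl-1,3,2-dioxaborolane F4. Suzuki–Miyaura coupling of F3 with F4 (Pd(OAc)2, SPhos, K3PO4, PhMe/H2O, 100 °C) would give 32, which is hydrogenolysed as in the second stage of step 18.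

Step 12. Positional selectivity may be lost, with iodine entering para to the benzyloxy group (C5) or ortho to the methoxy group (C2), or a second iodination may follow. The fallback fixes the carbon substituent at C4 by construction; it sets out from aryne precursor 17 and comes back at alkyne 25. Acyl-alkylation of the aryne from 17 with commercial 3-allylpentane-2,4-dione (CsF, MeCN, 80 °C) would give 3-[2-acetyl-3-(benzyloxy)phenyl]hex-5-en-2-one F5, and aldol condensation (NaOMe, MeOH) would give 8-(benzyloxy)-3-methyl-4-(prop-2-en-1-yl)naphthalen-1-ol F6. O-Methylation (MeI, K2CO3, DMF) would give 5-(benzyloxy)-4-methoxy-2-methyl-1-(prop-2-en-1-yl)naphthalene F7, and base-mediated alkene migration (KOtBu, DMSO, rt) would give 5-(benzyloxy)-4-methoxy-2-methyl-1-(prop-1-en-1-yl)naphthalene F8. Lemieux–Johnson cleavage (OsO4 cat., NaIO4, 2,6-lutidine, dioxane/H2O) would pass through 1-[5-(benzyloxy)-4-methoxy-2-methylnaphthalen-1-yl]propane-1,2-diol F9 to 5-(benzyloxy)-4-methoxy-2-methylnaphthalene-1-carbaldehyde F10. Ohira–Bestmann homologation (dimethyl (1-diazo-2-oxopropyl)phosphonate, K2CO3, MeOH) would then give 25.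

Step 17. The elimination may stall because the C8 phenoxide formed first lowers the acidity of the benzylic C1–H, or prolonged heating in base may degrade the electron-rich phenoxide. The fallback removes the sulfonyl group reductively and takes both oxidation levels by dehydrogenation; it sets out from 30 and comes back at 32. Cleavage of the N–S bond (SmI2, Et3N, H2O, THF, rt) would give 7-[5-(benzyloxy)-4-methoxy-2-methylnaphthalen-1-yl]-1,3-dimethyl-1,2,3,4-tetrahydroisoquinolin-8-ol F11. Dehydrogenation over Pd/C (mesitylene or decalin, reflux, Ar) would give 32, and the hydrogen stage of step 18 would finish the route.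

**Further compounds**

F1 | step 15 | 8-(benzyloxy)-1,3-dimethylisoquinoline | Cc1cc2cccc(OCc3ccccc3)c2c(C)n1
F2 | step 15 | 1,3-dimethylisoquinolin-8-ol | Cc1cc2cccc(O)c2c(C)n1
F3 | step 15 | 7-bromo-1,3-dimethylisoquinolin-8-ol | Cc1cc2ccc(Br)c(O)c2c(C)n1
F4 | step 15 | 2-[5-(benzyloxy)-4-methoxy-2-methylnaphthalen-1-yl]-4,4,5,5-tetramethyl-1,3,2-dioxaborolane | COc1cc(C)c(B2OC(C)(C)C(C)(C)O2)c2cccc(OCc3ccccc3)c12
F5 | step 12 | 3-[2-acetyl-3-(benzyloxy)phenyl]hex-5-en-2-one | C=CCC(C(C)=O)c1cccc(OCc2ccccc2)c1C(C)=O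
F6 | step 12 | 8-(benzyloxy)-3-methyl-4-(prop-2-en-1-yl)naphthalen-1-ol | C=CCc1c(C)cc(O)c2c(OCc3ccccc3)cccc12
F7 | step 12 | 5-(benzyloxy)-4-methoxy-2-methyl-1-(prop-2-en-1-yl)naphthalene | C=CCc1c(C)cc(OC)c2c(OCc3ccccc3)cccc12
F8 | step 12 | 5-(benzyloxy)-4-methoxy-2-methyl-1-(prop-1-en-1-yl)naphthalene (E/Z mixture) | CC=Cc1c(C)cc(OC)c2c(OCc3ccccc3)cccc12
F9 | step 12 | 1-[5-(benzyloxy)-4-methoxy-2-methylnaphthalen-1-yl]propane-1,2-diol (stereoisomer mixture) | CC(O)C(O)c1c(C)cc(OC)c2c(OCc3ccccc3)cccc12
F10 | step 12 | 5-(benzyloxy)-4-methoxy-2-methylnaphthalene-1-carbaldehyde | O=Cc1c(C)cc(OC)c2c(OCc3ccccc3)cccc12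
F11 | step 17 | 7-[5-(benzyloxy)-4-methoxy-2-methylnaphthalen-1-yl]-1,3-dimethyl-1,2,3,4-tetrahydroisoquinolin-8-ol (stereoisomer mixture) | CC1Cc2ccc(-c3c(C)cc(OC)c4c(OCc5ccccc5)cccc34)c(O)c2C(C)N1
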